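**Plan**

1. Retrosynthesis first cuts the six aryl–O–alkyl bonds (four O–CH3 and the two O–CH bonds of a five-carbon strap), then the biaryl bond C3'–C8'' as a dehydrogenative C–H/C–H coupling, then the two strap C–O bonds. This leads to biochanin A, prunetin and anti-pentane-2,4-diol.
2. Enabling feature: the target is the dehydrodimer of genistein, and the bond C3'–C8'' is the axis of a 2,2'-biphenol. C3' is ortho to O4' on ring B of one unit (para position blocked by C3 of ring C). C8'' lies between O7'' and O1'' and para to O5'' on ring A of the other unit. A three-carbon strap from O4' to O7'' holds these two electron-rich CH carbons together.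
3. Forward order: no ring of the target is built, since both isoflavones are bought as complementary monomethyl ethers. O7 of biochanin A is joined to the strap, the strap to O4' of prunetin, and both chelated 5-OH groups are capped. The temporary nine-membered ring is then closed at C3'–C8'', and the strap and all methyl groups are removed together.
4. Stereochemistry: two Mitsunobu inversions turn the anti-diol of the appropriate hand into an anti-configured strap. Its two stereocenters should dictate the M sense of the axis in the coupling, and the axis is carried unchanged through the last step.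

Key step: step 4

Remark: the SMILES carries no descriptor for the biaryl axis, so M is taken from the name (C4' ranks above C2', C8a'' above C7'', so M means a positive dihedral C4'–C3'–C8''–C7''), and the axis is assumed to be configurationally stable at room temperature. Plain and single-primed locants refer to the prunetin-derived unit, double- and triple-primed locants to the biochanin-derived unit.

**Step 1**
Reactants: 1 biochanin A; 2 anti-pentane-2,4-diol (enantiomer chosen for the M axis of 7)
Product: 3 5-hydroxy-7-[(syn-4-hydroxypentan-2-yl)oxy]-3-(4-methoxyphenyl)-4H-chromen-4-one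
Conditions: 2 (3 equiv), PPh3, DIAD, THF, 0 °C to rt
Reagents that add atoms: none
Why: Mitsunobu etherification in which the non-chelated, most acidic 7-OH of 1 (the 5-OH is tied up in a hydrogen bond to the C4 carbonyl) displaces one activated hydroxyl of the diol used in excess, with SN2 inversion at this carbinol that turns the anti-diol into the syn mono-ether 3 while the other carbinol stays untouched.

**Step 2**
Reactants: 3 mono-ether alcohol; 4 prunetin
Product: 5 5-hydroxy-7-({anti-4-[4-(5-hydroxy-7-methoxy-4-oxo-4H-chromen-3-yl)phenoxy]pentan-2-yl}oxy)-3-(4-methoxyphenyl)-4H-chromen-4-one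
Conditions: 4 (1.2 equiv), PPh3, DIAD, THF, 0 °C to rt
Reagents that add atoms: none
Why: second Mitsunobu etherification in which the only free non-chelated phenol of prunetin, the 4'-OH, attacks the remaining carbinol of 3 with inversion, so that the strap becomes anti, as known for stepwise arylation of pentane-2,4-diol with two different phenols.

**Step 3**
Reactants: 5 strapped bis-isoflavone
Product: 6 7-({anti-4-[4-(5,7-dimethoxy-4-oxo-4H-chromen-3-yl)phenoxy]pentan-2-yl}oxy)-5-methoxy-3-(4-methoxyphenyl)-4H-chromen-4-one
Conditions: MeI (excess), K2CO3, DMF, 50 °C
Reagents that add atoms: iodomethane, CI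
Why: Williamson O-methylation of the two chelated 5-hydroxyls under forcing carbonate conditions, which removes the oxidisable chelating phenols and makes C8'' (para to the new 5''-OMe) the most nucleophilic CH of ring A of the biochanin unit, in line with the known C8 selectivity of electrophilic substitution on 5,7-dialkoxy(iso)flavones; no stereocenter is touched.

**Step 4**
Reactants: 6 permethylated strapped bis-isoflavone
Product: 7 (M)-configured strapped biaryl, 6 less two hydrogens, with C3' bonded to C8'' inside a nine-membered 1,5-dioxonine ring
Conditions: PhI(OCOCF3)2 (1.1 equiv), (CF3)2CHOH/CH2Cl2, 0.002 M, −20 to 0 °C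
Reagents that add atoms: none
Why: Proposed new method: the trivalent iodine reagent in the fluoroalcohol should oxidise by single-electron transfer the para-blocked 4-alkoxyphenyl ring B of the prunetin unit (or, with the same outcome, ring A of the biochanin unit) to an arene radical cation, which is attacked across the strap by the other ring so that C8'' bonds to C3', and a second electron transfer with loss of two protons gives the biaryl. The closest known reaction types are the hypervalent-iodine oxidative biaryl coupling of phenol ethers (including its intramolecular medium-ring versions and the ortho substitution of para-substituted anisoles through their radical cations) and the diastereoselective intramolecular Ullmann coupling of bis(2-iodoaryl) ethers of pentane-2,4-diol, of which this step is the dehydrogenative version. The only ring closed is the temporary nine-membered ring C4'–C3'–C8''–C7''–O–CH(CH3)–CH2–CH(CH3)–O, closed at the C3'–C8'' carbon–carbon bond with both reacting carbons inside the ring (endo attack of an arene on the strapped arene radical cation). No stereocenter is formed; the axis is controlled by the two carbinol carbons, because the strap can span O4' and O7'' only in a twist with both O–C–C–C torsions gauche in the same sense, and for a strap of the appropriate hand this twist keeps both methyl groups outward (anti to the far strap carbon) only when the dihedral C4'–C3'–C8''–C7'' is positive, that is M, whereas the P axis would force a methyl group into a syn-pentane contact with the opposite aryl oxygen. The step needs cross-coupling over intermolecular coupling (secured by the strap and high dilution), C8'' over C6'' (C8'' is para to 5''-OMe and flanked only by the tied-back ring oxygen, C6'' sits between two alkoxy groups) and ortho attack on ring B (its para position carries the chromone and its two ortho positions are equivalent).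

**Step 5**
Reactants: 7 (M)-strapped biaryl
Product: 8 (M)-bisoflavolin D
Conditions: BBr3 (excess), CH2Cl2, −78 °C to rt; then H2O
Reagents that add atoms: none
Why: boron tribromide ether cleavage, in which Lewis acid complexation and bromide attack should remove the four methyl groups and both secondary carbons of the strap (the known way to take a pentane-2,4-diol strap off a biaryl diol) at or below room temperature, where the tri-ortho-substituted axis set in step 4 should not rotate, so that the M configuration is carried into 8.

**Compound list**

1 | biochanin A, 5,7-dihydroxy-3-(4-methoxyphenyl)-4H-chromen-4-one | O=c1c(-c2ccc(OC)cc2)coc2cc(O)cc(O)c12 | starting material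
2 | anti-pentane-2,4-diol (one enantiomer; diol and strap stereochemistry not shown in any SMILES) | CC(O)CC(C)O | starting material
3 | 5-hydroxy-7-[(syn-4-hydroxypentan-2-yl)oxy]-3-(4-methoxyphenyl)-4H-chromen-4-one | O=c1c(-c2ccc(OC)cc2)coc2cc(OC(C)CC(C)O)cc(O)c12 | intermediate
4 | prunetin, 5-hydroxy-3-(4-hydroxyphenyl)-7-methoxy-4H-chromen-4-one | O=c1c(-c2ccc(O)cc2)coc2cc(OC)cc(O)c12 | starting material
5 | 5-hydroxy-7-({anti-4-[4-(5-hydroxy-7-methoxy-4-oxo-4H-chromen-3-yl)phenoxy]pentan-2-yl}oxy)-3-(4-methoxyphenyl)-4H-chromen-4-one | O=c1c(-c2ccc(OC)cc2)coc2cc(OC(C)CC(C)Oc3ccc(cc3)-c3coc4cc(OC)cc(O)c4c3=O)cc(O)c12 | intermediate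
6 | 7-({anti-4-[4-(5,7-dimethoxy-4-oxo-4H-chromen-3-yl)phenoxy]pentan-2-yl}oxy)-5-methoxy-3-(4-methoxyphenyl)-4H-chromen-4-one | O=c1c(-c2ccc(OC)cc2)coc2cc(OC(C)CC(C)Oc3ccc(cc3)-c3coc4cc(OC)cc(OC)c4c3=O)cc(OC)c12 | intermediate
7 | (M)-strapped biaryl: C3' of ring B of the 5,7-dimethoxyisoflavone unit bonded to C8'' of the 5''-methoxy-3''-(4-methoxyphenyl)chromone unit, O4' and O7'' bridged by anti-pentane-2,4-diyl (nine-membered 1,5-dioxonine ring), M axis | O=c1c(-c2ccc(OC)cc2)coc2c1c(OC)cc1OC(C)CC(C)Oc3ccc(cc3-c21)-c1coc2cc(OC)cc(OC)c2c1=O | intermediate
8 | (M)-bisoflavolin D, the 3',8''-linked genistein dimer with M axis | O=c1c(-c2ccc(O)c(-c3c(O)cc(O)c4c(=O)c(-c5ccc(O)cc5)coc34)c2)coc2cc(O)cc(O)c12 | target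

**Step count**

Total step count: 5. Longest linear sequence: 5 steps (1 → 3 → 5 → 6 → 7 → 8).

**Steps most likely to fail**

Step 4 (proposed new method). Electron transfer may not occur on arenes that each carry a conjugated chromone carbonyl. The radical cation may also be trapped between molecules or at C6'' instead of closing the nine-membered ring, and the more electron-rich biaryl product may be oxidised further. The fallback uses known chemistry, sets out from 3 and 4 and comes back at 7:
- 3 is methylated at its chelated 5-OH (MeI, K2CO3, DMF) to 7-[(syn-4-hydroxypentan-2-yl)oxy]-5-methoxy-3-(4-methoxyphenyl)-4H-chromen-4-one F1.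
- F1 is iodinated para to the 5-methoxy group (I2, CF3CO2Ag, CH2Cl2, 0 °C) to its 8-iodo derivative F2.
- Prunetin 4 is iodinated ortho to its phenoxide (I2, KI, NaHCO3, aqueous THF) to 3'-iodoprunetin F3.
- Mitsunobu etherification of F2 with F3 (PPh3, DIAD, THF) should give with inversion the anti-strapped bis-iodide with one free 5-OH F4.
- Methylation (MeI, K2CO3, DMF) gives the fully methylated anti-strapped bis-iodide F5.
- Intramolecular Ullmann coupling (activated Cu powder, DMF, 100 °C) should then close the same nine-membered ring under the same strap control and give 7.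

Step 5. Cleavage of the two hindered secondary alkyl aryl ethers or of the two non-chelated methyl ethers may be incomplete at temperatures low enough to avoid slow rotation about the axis in the Lewis-acidic medium. The fallback sets out from 7 and comes back at 8:
- BCl3 (CH2Cl2, −78 to 0 °C) cleaves secondary alkyl aryl ethers and peri-chelated methoxy groups but not ordinary anisoles. It should first remove the strap and the two 5-O-methyl groups to give (M)-7,4'''-di-O-methylbisoflavolin D F6.
- The two remaining methyl groups, both remote from the axis, are then removed with the hard acid/soft nucleophile pair AlBr3/EtSH (CH2Cl2, 0 °C) to give 8.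

Step 2. The activated secondary alcohol may eliminate to an alkene, or conversion may stay low with the less acidic 4'-phenol. The fallback sets out from 3 and comes back at 5:
- 3 is converted with retention into syn-4-{[5-hydroxy-3-(4-methoxyphenyl)-4-oxo-4H-chromen-7-yl]oxy}pentan-2-yl methanesulfonate F7 (MsCl, Et3N, CH2Cl2, 0 °C).
- The sulfonate is displaced by the 4'-phenoxide of prunetin 4 (Cs2CO3, DMF, 50 °C) in a Williamson etherification with the same inversion, giving 5.

**Further compounds**

F1 | step 4 | 7-[(syn-4-hydroxypentan-2-yl)oxy]-5-methoxy-3-(4-methoxyphenyl)-4H-chromen-4-one | O=c1c(-c2ccc(OC)cc2)coc2cc(OC(C)CC(C)O)cc(OC)c12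
F2 | step 4 | 7-[(syn-4-hydroxypentan-2-yl)oxy]-8-iodo-5-methoxy-3-(4-methoxyphenyl)-4H-chromen-4-one | O=c1c(-c2ccc(OC)cc2)coc2c(I)c(OC(C)CC(C)O)cc(OC)c12
F3 | step 4 | 3'-iodoprunetin, 5-hydroxy-3-(4-hydroxy-3-iodophenyl)-7-methoxy-4H-chromen-4-one | O=c1c(-c2ccc(O)c(I)c2)coc2cc(OC)cc(O)c12
F4 | step 4 | anti-strapped bis-iodide with one free 5-OH, 5-hydroxy-3-[3-iodo-4-({anti-4-[(8-iodo-5-methoxy-3-(4-methoxyphenyl)-4-oxo-4H-chromen-7-yl)oxy]pentan-2-yl}oxy)phenyl]-7-methoxy-4H-chromen-4-one | O=c1c(-c2ccc(OC)cc2)coc2c(I)c(OC(C)CC(C)Oc3ccc(cc3I)-c3coc4cc(OC)cc(O)c4c3=O)cc(OC)c12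
F5 | step 4 | fully methylated anti-strapped bis-iodide, the 5-O-methyl ether of F4 | O=c1c(-c2ccc(OC)cc2)coc2c(I)c(OC(C)CC(C)Oc3ccc(cc3I)-c3coc4cc(OC)cc(OC)c4c3=O)cc(OC)c12
F6 | step 5 | (M)-7,4'''-di-O-methylbisoflavolin D | O=c1c(-c2ccc(O)c(-c3c(O)cc(O)c4c(=O)c(-c5ccc(OC)cc5)coc34)c2)coc2cc(OC)cc(O)c12
F7 | step 2 | syn-4-{[5-hydroxy-3-(4-methoxyphenyl)-4-oxo-4H-chromen-7-yl]oxy}pentan-2-yl methanesulfonate | O=c1c(-c2ccc(OC)cc2)coc2cc(OC(C)CC(C)OS(C)(=O)=O)cc(O)c12
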